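The central 1,3-diketone is cut by a crossed Claisen condensation into a ring B aryl methyl ketone and a ring A benzoate. Ring A bears oxygen on C2 and C4, the prenyl group on C3 between them and hydrogen on C5 and C6; this is the pattern obtained when a β-keto ester that already carries the prenyl group on its γ-carbon is wrapped around a three-carbon ynoate. The key step therefore assembles ring A in one operation from an acyclic keto ester and methyl propiolate: a Michael addition forms C1–C6, a Claisen closure forms C3–C4, and aromatisation delivers the 3-prenyl-β-resorcylate with every substituent in place.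

Key step: step 2

Assumption: enolates and phenoxides formed by deprotonation are treated as ionised forms of the numbered compounds, and the target is drawn as its diketo tautomer.

Step 1
Reactants: 1 methyl acetoacetate; 2 prenyl bromide (1-bromo-3-methylbut-2-ene)
Product: 3 methyl 7-methyl-3-oxooct-6-enoate
Conditions: NaH (1.1 equiv), THF, 0 °C; n-BuLi (1.05 equiv), 0 °C; 2 (1.0 equiv), 0 °C to rt; aq. HCl work-up
Reagents that add atoms: none
Why: γ-alkylation of a β-keto ester dianion, in which the more basic terminal carbanion should displace bromide from the primary allylic halide (SN2) and leave the doubly activated C2 position untouched.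

Step 2
Reactants: 3 methyl 7-methyl-3-oxooct-6-enoate; 4 methyl propiolate
Product: 6 methyl 2,4-dihydroxy-3-(3-methylbut-2-enyl)benzoate, via Michael adduct 5 (not isolated)
Conditions: NaH (1.05 equiv), THF, 0 °C; 4 (1.0 equiv, slow addition), 0 °C to rt; then LiN(i-Pr)2 (1.3 equiv), −78 °C to rt; aq. HCl work-up
Reagents that add atoms: none
Why: Proposed new method: the sodium enolate of 3 should add through C2 to the β-carbon of 4 (Michael addition, bond C1–C6) to give the glutaconate-type anion 5, whose delocalised three-carbon unit can rotate into the cis geometry; LiN(i-Pr)2 then removes a proton from the γ-methylene next to the ketone, and this carbanion attacks the acrylate ester carbonyl (bond C3–C4), methoxide is expelled and the cyclic dione tautomerises to the resorcylate. The closest known reactions are the Michael–Dieckmann [3+3] resorcinol synthesis from acetonedicarboxylate anions and alkynoates and the Michael–Claisen condensation of acetoacetates with enoates to dihydroresorcylates; new here is the combination of an alkynoate with a γ-carbon activated by one carbonyl only. For that reason the second deprotonation is entrusted to a strong amide base in THF rather than to alkoxide in alcohol, which would hold the γ-carbanion at a vanishing concentration and could add methanol to 4. Ring A closes in a 6-exo-trig acylation and no stereocentre is formed. The step needs site selectivity (C2 before the γ-carbon), which the higher acidity of the C2 hydrogens of 3 and the sequential addition of the two bases secure, since no γ-carbanion exists while 4 is present. It also needs C- over O-acylation, which should follow because the 2-pyranone from O-attack can be reopened by the liberated methoxide whereas aromatisation removes the C-acylation product from all equilibria.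

Step 3
Reactants: 6 methyl 2,4-dihydroxy-3-(3-methylbut-2-enyl)benzoate
Product: 7 methyl 2-hydroxy-4-(methoxymethoxy)-3-(3-methylbut-2-enyl)benzoate
Conditions: MOMCl (1.1 equiv), K2CO3, acetone, 0 °C to rt
Reagents that add atoms: chloromethyl methyl ether (MOMCl), COCCl
Why: Williamson-type O-alkylation that should take place only at the more acidic, unchelated 4-hydroxyl, because the 2-hydroxyl is held in a hydrogen bond to the ester carbonyl and is flanked on both sides.

Step 4
Reactants: 7 methyl 2-hydroxy-4-(methoxymethoxy)-3-(3-methylbut-2-enyl)benzoate
Product: 8 methyl 2-methoxy-4-(methoxymethoxy)-3-(3-methylbut-2-enyl)benzoate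
Conditions: MeI (3 equiv), K2CO3, DMF, 50 °C
Reagents that add atoms: iodomethane (MeI), CI
Why: Williamson O-methylation of the remaining chelated phenol, which a polar aprotic solvent and mild heating should drive to completion while the MOM acetal, the ester and the prenyl group are inert to carbonate.

Step 5
Reactants: 9 4-hydroxyacetophenone; 2 prenyl bromide
Product: 10 1-[4-hydroxy-3-(3-methylbut-2-enyl)phenyl]ethanone
Conditions: NaH (1.0 equiv), toluene, 0 °C to rt; 2 (1.0 equiv), rt to 60 °C
Reagents that add atoms: none
Why: ortho-C-alkylation of a sodium phenoxide in a non-polar medium, where tight ion pairing shields oxygen and steers the allylic bromide to the ring carbon; the para position is blocked by the acetyl group and the two ortho positions are equivalent, so one mono-C-prenyl isomer is expected.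

Step 6
Reactants: 10 1-[4-hydroxy-3-(3-methylbut-2-enyl)phenyl]ethanone
Product: 11 1-[4-(methoxymethoxy)-3-(3-methylbut-2-enyl)phenyl]ethanone
Conditions: MOMCl (1.3 equiv), K2CO3, acetone, rt
Reagents that add atoms: chloromethyl methyl ether (MOMCl), COCCl
Why: Williamson-type O-alkylation of the only acidic group, since carbonate does not enolise the methyl ketone appreciably, giving a phenol protection that withstands the strongly basic coupling.

Step 7
Reactants: 8 methyl 2-methoxy-4-(methoxymethoxy)-3-(3-methylbut-2-enyl)benzoate; 11 1-[4-(methoxymethoxy)-3-(3-methylbut-2-enyl)phenyl]ethanone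
Product: 12 1-[2-methoxy-4-(methoxymethoxy)-3-(3-methylbut-2-enyl)phenyl]-3-[4-(methoxymethoxy)-3-(3-methylbut-2-enyl)phenyl]propane-1,3-dione
Conditions: NaH (3 equiv), THF, reflux, slow addition of 11 to 8 (1.2 equiv); cold aq. HCl to pH 5
Reagents that add atoms: none
Why: crossed Claisen condensation in which only the ketone can form an enolate and the ester has no α-hydrogen, and deprotonation of the product to its sodium β-diketonate should pull the equilibrium to the coupled product.

Step 8
Reactants: 12 1-[2-methoxy-4-(methoxymethoxy)-3-(3-methylbut-2-enyl)phenyl]-3-[4-(methoxymethoxy)-3-(3-methylbut-2-enyl)phenyl]propane-1,3-dione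
Product: 13 1-[4-hydroxy-2-methoxy-3-(3-methylbut-2-enyl)phenyl]-3-[4-hydroxy-3-(3-methylbut-2-enyl)phenyl]propane-1,3-dione
Conditions: HCl (about 1 M, from conc. aq. HCl), MeOH, rt to 40 °C, stopped at full conversion
Reagents that add atoms: none
Why: acid-catalysed transacetalisation of both MOM ethers to methanol, kept dilute and at or below 40 °C, the usual way to unmask ortho-prenylphenols without closing the prenyl groups onto the free hydroxyls; the aryl methyl ether and the β-diketone should be inert.

Compound list
1 | methyl acetoacetate (methyl 3-oxobutanoate) | CC(=O)CC(=O)OC | starting material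
2 | prenyl bromide (1-bromo-3-methylbut-2-ene) | CC(C)=CCBr | starting material
3 | methyl 7-methyl-3-oxooct-6-enoate | COC(=O)CC(=O)CCC=C(C)C | intermediate
4 | methyl propiolate (methyl prop-2-ynoate) | C#CC(=O)OC | starting material
5 | dimethyl 4-(5-methylhex-4-enoyl)pent-2-enedioate, formed as its sodium salt (2E/2Z mixture that interconverts through the anion) | COC(=O)C=CC(C(=O)CCC=C(C)C)C(=O)OC | intermediate (not isolated)
6 | methyl 2,4-dihydroxy-3-(3-methylbut-2-enyl)benzoate | COC(=O)c1ccc(O)c(CC=C(C)C)c1O | intermediate
7 | methyl 2-hydroxy-4-(methoxymethoxy)-3-(3-methylbut-2-enyl)benzoate | COCOc1ccc(C(=O)OC)c(O)c1CC=C(C)C | intermediate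
8 | methyl 2-methoxy-4-(methoxymethoxy)-3-(3-methylbut-2-enyl)benzoate | COCOc1ccc(C(=O)OC)c(OC)c1CC=C(C)C | intermediate
9 | 4-hydroxyacetophenone (1-(4-hydroxyphenyl)ethanone) | CC(=O)c1ccc(O)cc1 | starting material
10 | 1-[4-hydroxy-3-(3-methylbut-2-enyl)phenyl]ethanone | CC(=O)c1ccc(O)c(CC=C(C)C)c1 | intermediate
11 | 1-[4-(methoxymethoxy)-3-(3-methylbut-2-enyl)phenyl]ethanone | CC(=O)c1ccc(OCOC)c(CC=C(C)C)c1 | intermediate
12 | 1-[2-methoxy-4-(methoxymethoxy)-3-(3-methylbut-2-enyl)phenyl]-3-[4-(methoxymethoxy)-3-(3-methylbut-2-enyl)phenyl]propane-1,3-dione | COCOc1ccc(C(=O)CC(=O)c2ccc(OCOC)c(CC=C(C)C)c2)c(OC)c1CC=C(C)C | intermediate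
13 | 1-[4-hydroxy-2-methoxy-3-(3-methylbut-2-enyl)phenyl]-3-[4-hydroxy-3-(3-methylbut-2-enyl)phenyl]propane-1,3-dione (no stereocentres) | COc1c(C(=O)CC(=O)c2ccc(O)c(CC=C(C)C)c2)ccc(O)c1CC=C(C)C | target

Total step count: 8. Longest linear sequence: 6 steps (steps 1, 2, 3, 4, 7, 8); steps 5 and 6 form the convergent ring B branch.

Steps most likely to fail

Step 2 (proposed new method). The Claisen closure may stall, because the ester that has to be attacked shares the charge of the delocalised anion. The open-chain anion may also drain into the 2-pyranone by O-acylation, or the propiolate may oligomerise before the Michael addition is complete. The fallback sets out from 3 and closes the ring one oxidation level lower with known chemistry. Compound 3 and methyl acrylate, with NaOMe in MeOH at reflux, should give the Michael adduct dimethyl 2-(5-methylhex-4-enoyl)pentanedioate F1. Under the same conditions F1 should undergo Claisen closure through the γ-carbon to methyl 3-(3-methylbut-2-enyl)-2,4-dioxocyclohexane-1-carboxylate F2, the classical route to dihydroresorcylates. The dianion of F2 (LiN(i-Pr)2, 2.2 equiv, THF, −78 °C) should be selenenylated by PhSeBr at the ester-bearing carbon to give methyl 3-(3-methylbut-2-enyl)-2,4-dioxo-1-(phenylselanyl)cyclohexane-1-carboxylate F3. Oxidation with H2O2 in CH2Cl2/pyridine at 0 °C should give the selenoxide methyl 3-(3-methylbut-2-enyl)-2,4-dioxo-1-(phenylseleninyl)cyclohexane-1-carboxylate F4. Syn-elimination of F4 towards C6 and tautomerisation should deliver 6, where the route is rejoined.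

Step 5. O-alkylation, double alkylation and acid-induced ring closure of the product onto its own phenol may erode the C-monoprenylation of the deactivated phenoxide. The fallback sets out from 9 and replaces the phenoxide alkylation by a cross-coupling. Iodination with N-iodosuccinimide and catalytic TsOH in MeCN should give 1-(4-hydroxy-3-iodophenyl)ethanone F5. MOMCl and K2CO3 in acetone should give 1-[3-iodo-4-(methoxymethoxy)phenyl]ethanone F6. A Stille coupling of F6 with tributyl(3-methylbut-2-enyl)stannane (Pd(PPh3)4, DMF, 90 °C) should deliver 11 directly, so the route is rejoined at 11 and 10 is bypassed.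

Step 7. Acylation of the ketone enolate by the electron-rich, ortho-substituted ester may be slower than self-aldol condensation of the ketone, so that the enolate is consumed unproductively. The fallback sets out from 8 and uses a more reactive acyl donor with a preformed lithium enolate at low temperature. Saponification (LiOH, THF/MeOH/H2O, 50 °C, careful acidification to pH 4) should give 2-methoxy-4-(methoxymethoxy)-3-(3-methylbut-2-enyl)benzoic acid F7. 1,1'-Carbonyldiimidazole in THF should convert F7 into the acyl imidazolide (1H-imidazol-1-yl)[2-methoxy-4-(methoxymethoxy)-3-(3-methylbut-2-enyl)phenyl]methanone F8. Addition of F8 to the lithium enolate of 11 (LiN(SiMe3)2, 2.2 equiv, THF, −78 °C to 0 °C) should give 12, where the route is rejoined.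

Further compounds
F1 | step 2 | dimethyl 2-(5-methylhex-4-enoyl)pentanedioate (racemic, not isolated) | COC(=O)CCC(C(=O)CCC=C(C)C)C(=O)OC
F2 | step 2 | methyl 3-(3-methylbut-2-enyl)-2,4-dioxocyclohexane-1-carboxylate (racemic diastereomer and tautomer mixture; stereocentres are lost on aromatisation) | COC(=O)C1CCC(=O)C(CC=C(C)C)C1=O
F3 | step 2 | methyl 3-(3-methylbut-2-enyl)-2,4-dioxo-1-(phenylselanyl)cyclohexane-1-carboxylate (racemic diastereomer mixture) | COC(=O)C1([Se]c2ccccc2)CCC(=O)C(CC=C(C)C)C1=O
F4 | step 2 | methyl 3-(3-methylbut-2-enyl)-2,4-dioxo-1-(phenylseleninyl)cyclohexane-1-carboxylate (racemic diastereomer mixture, not isolated) | COC(=O)C1([Se](=O)c2ccccc2)CCC(=O)C(CC=C(C)C)C1=O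
F5 | step 5 | 1-(4-hydroxy-3-iodophenyl)ethanone | CC(=O)c1ccc(O)c(I)c1
F6 | step 5 | 1-[3-iodo-4-(methoxymethoxy)phenyl]ethanone | CC(=O)c1ccc(OCOC)c(I)c1
F7 | step 7 | 2-methoxy-4-(methoxymethoxy)-3-(3-methylbut-2-enyl)benzoic acid | COCOc1ccc(C(=O)O)c(OC)c1CC=C(C)C
F8 | step 7 | (1H-imidazol-1-yl)[2-methoxy-4-(methoxymethoxy)-3-(3-methylbut-2-enyl)phenyl]methanone | COCOc1ccc(C(=O)n2ccnc2)c(OC)c1CC=C(C)C
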